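X cannot hold more Z than the 1.20 mM of X charged.

    E + G + Z → D + 2 Z (k1 = 160 L² mol⁻² s⁻¹, Ea1 = 38.0 kJ mol⁻¹)
    E + G → D + Z (k2 = 0.057 L mol⁻¹ s⁻¹, Ea2 = 53.0 kJ mol⁻¹)
    2 E → E2 (k3 = 0.13 L mol⁻¹ s⁻¹, Ea3 = 62.0 kJ mol⁻¹)
    X + Z ⇌ X.Z, settled at all times (K4 = 2.9 × 10⁵ L mol⁻¹, ΔH4 = −32.0 kJ mol⁻¹)
    (constants at 25 °C)

- delta: E 24 mM; G 1.00 equiv; X 0.0500 equiv; temperature 25 °C; time 50 s
- eta: E 24 mM; G 1.00 equiv; X 0.0500 equiv; temperature 33 °C; time 50 s

- a species is counted by the E in it: one E2 counts as two
- a doubled species enters its step squared and goes two at a time
- constants are those at 25 °C; use the activation energies and enthalpies for any other temperature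

* which of these there is most of at the end, counted by the E in it, delta (E / D)
* which of these there is most of at the end, counted by the E in it, eta (E / D)
* amount of the one of these that there is most of at the end, in percent of the E charged, delta
* amount of the one of these that there is most of at the end, in percent of the E charged, eta

I write the balance of X, the smallest charge at 1.20 mM. I call E + G + Z the Z-assisted step and E + G the plain step. From 25 °C to 33 °C, the Z-assisted step gains a factor 1.49, the plain step 1.75, and dimerisation 1.92. My ladder runs from fastest to slowest.

1. X and Z stand at balance at once. In delta, with X half filled, free [Z] is 1/K4, so the Z-assisted step runs slower than the plain step, at 0.00968 of its rate.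

2. Once X is filled, Z multiplies in a growth time 1/(k1[E][G]). At the charged amounts this is 10.9 s in delta and 7.27 s in eta.

3. In delta, 41.1 s is the buffer time t_b: the time in which the plain step, with E thinned by dimerisation, makes as much Z as X was charged. In eta, t_b is 23.8 s.

4. The first half-life of E by dimerisation is 160 s in delta and 83.4 s in eta.

5. The plain step is slower than dimerisation, with a half-life of 731 s in delta.

Delta has 8.95 s left after t_b, less than one growth time. Eta has 26.2 s, or 3.60 growth times.

Taking the plain step and dimerisation together as one second-order loss of E, I get 72.4% of E in delta and 58.2% in eta. I commit to the first figure, and to E leading in both flasks. For eta I expect less than the second figure, because t_b ends before the time does.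

The forecast gives E at 72% (69% to 75%) in delta, and E at 50% (45% to 55%) in eta. Its ground for eta is that “dimerisation also speeds up, so unreacted E still leads”. For eta its figure is lower than mine.

The simulation gives E at 71.5% in delta, with D at 6.02%, and E at 49.9% in eta, with D at 16.5%. Both stand within the forecast's ranges.

In eta at 17.6 s, inside t_b, dimerisation uses E 4.1 times as fast as the plain step. At 50.0 s, past t_b, the half-life of E by the Z-assisted step is shorter than by the plain step, 52 s against 5.8 min.

Now take eta with 2.50 equiv of G. Its t_b is 8.80 s and its growth time 2.91 s, so 14.2 growth times remain and I expect D to lead. The simulation gives D at 81.7%, with E at 0.422%.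

The constants were drawn at random within sensible limits.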